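**Compound numbers used throughout:** 1 and 2 starting materials, 3 propargyl ether, 4 and 5 imine intermediates, 6 allenyl ether aldehyde, 7 zinc alkoxide, 8 cis-hydroxy nitrile, 9 ketimine, 10 hydroxy ketone, 11 acetoxy ketone, 12 (R)-carbinol, 13 tigloyl chloride, 14 tiglate, 15 allylic alcohol, 16 target.

## Analysis of the target

Target 16 is a 2,3-dihydro-1-benzofuran (ring A = benzene, ring B = O1–C2–C3–C3a–C7a) with a 1-formylvinyl group on C2, an acetoxy group on C3 and a 1-(tigloyloxy)ethyl group on C5, para to O1. C2 and C3 are both S and cis on ring B, the more crowded arrangement; the side-chain carbinol carbon C1' is R and too remote for any relay, so it needs its own catalyst-controlled event. The enal is an allylic aryl ether (CH2=C–C2–O1): a nucleophile that adds to the CH2 terminus can expel O1 (SN2'), opening ring B reversibly and eroding C2. The C3 acetate is benzylic and anti to C2–H, so base or acid can eliminate acetic acid and aromatise ring B to a benzofuran. The C1' ester sits para to O1 and can ionise under acid toward a para-quinone methide, which would racemise C1'. The structural feature that invites the key step is the array O–C3–C2(O1)–C(=CH2)–C: a homoallylic alcohol whose allylic carbon C2 carries O1 and whose inner alkene carbon carries one more carbon. This is the retron of an allene–aldehyde alkylative cyclization, in which the oxygen-bearing allene carbon bonds to the aldehyde carbon (C2–C3) and the central allene carbon receives a one-carbon group. The difficulty is to make ring B cis and enantiopure from a flat precursor, to differentiate two secondary benzylic esters, and to reach the aldehyde oxidation level last without opening any of the three decomposition channels.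

## Retrosynthetic reasoning

**16 ⇒ 15 ⇒ 14.** The enal is the most fragile group, so it is made last. The formyl carbon is traced back to the methyl of an isopropenyl group: first the C=O of 16 to the CH2OH of 15, then the C–O bond of 15 to an allylic C–H of 14. This keeps the side chain a robust isopropenyl group during every basic or nucleophilic step. The forward reactions must oxidise only the isopropenyl methyl, not C2–H and not the electron-poor tiglate.

**14 ⇒ 12 + 13, and 12 ⇒ 11.** The tiglate C–O bond is cut to give carbinol 12 and acid chloride 13; acylation keeps the C1' configuration. The C1'–H bond of 12 is then cut to give aryl methyl ketone 11. The forward reduction must set the R configuration by catalyst control alone and must leave the isopropenyl group and the C3 acetate untouched.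

**11 ⇒ 10 ⇒ 8.** The C3 acetate is removed to give 10, and the acetyl group is traced to the nitrile of 8 by cutting the C(acyl)–CH3 bond. A nitrile is chosen as the C5 handle because a methyl ketone would enolise and condense with the aldehyde during the base-mediated allene formation, and an aryl halide would not survive zerovalent nickel. Acetylating C3–OH before the ketone is reduced keeps the two secondary alcohols apart in time, so no selective acylation is ever needed.

**8 ⇒ 6 (key disconnection).** Two bonds are cut at once: C2–C3 of ring B and the bond from the inner alkene carbon to its methyl group. This reveals the achiral, planar allenyl ether aldehyde 6. The forward step must close ring B, set C2 and C3 cis with absolute control, and complete the three-carbon side chain by methyl transfer. It is cut here and not at O1–C2 or at C3–O because only this cut makes carbon–carbon bonds and both stereocentres in one event.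

**6 ⇒ 3 ⇒ 1 + 2.** The allenyl ether is the prototropic isomer of propargyl ether 3. The base needed for the shift would also add the terminal alkyne to a free aldehyde, so the aldehyde travels through this operation as imines 4 and 5 in the same flask. The O–CH2 bond of 3 is cut to give phenol 1 and bromide 2.

## Alternatives that were turned down

**Alternative 1:** the textbook route. Disconnection at C3–H: the cis alcohol comes from hydride addition to the face of a benzofuran-3(2H)-one opposite the C2 substituent, the key intermediate being ketone A1; the forward key step is a cis-selective reduction, or an asymmetric transfer hydrogenation with dynamic kinetic resolution. It was turned down for three reasons. A1 is a β,γ-unsaturated ketone whose enol is an aromatic 3-hydroxybenzofuran, so double-bond migration into conjugation with the carbonyl is a permanent drain and C2 is never configurationally secure. Building the coumaranone and then attaching an isopropenyl group at C2 without that migration costs more steps than the whole front end of the chosen route. The key step itself forms no carbon–carbon bond and closes no ring.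

**Alternative 2:** disconnection at O1–C2. The forward key step is a zerovalent-palladium-catalysed cyclization of the trans vinyl epoxide A2, in which double inversion at C2 would give the cis product. It was turned down because the π-allyl intermediate offers the phenoxide two termini, and attack at the unsubstituted one closes a seven-membered ring instead of ring B. An ortho-hydroxyaryl epoxide also ionises at its benzylic carbon with help from the phenol, which scrambles C3. A2 has no allylic alcohol handle for a reliable asymmetric epoxidation. Finally, the step only makes a carbon–oxygen bond, so the C2–C3 bond and both stereocentres must be built beforehand.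

**Alternative 3:** C–H oxidation logic. Ring B is closed first without the C3 oxygen, by enantioselective oxidative (Wacker-type) cyclization of prenylphenol A4 with a chiral divalent palladium catalyst to give A3, and C3–H is then oxygenated. It was turned down because the C3 oxidation has to choose among several activated C–H bonds (C3 benzylic, C2 allylic and α-oxy, later the side-chain benzylic one) and must deliver oxygen to the face already occupied by the isopropenyl group. A radical or cation at C3 is trapped trans or loses C2–H to aromatise. The usual remedy, over-oxidation to the ketone and reduction, leads straight back to A1. Enantiocontrol in such cyclizations is also weaker for trisubstituted prenyl alkenes than for tetrasubstituted ones.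

Key step: step 3

## Route

Remark: the sense of induction of the chiral ligand in step 3 cannot be derived with confidence from a model; the route is written for the ligand antipode that gives the 2S,3S series, to be identified in the first run by correlation with material from the fallback.

**Step 1**
Reactants: 1 3-formyl-4-hydroxybenzonitrile; 2 3-bromoprop-1-yne (propargyl bromide)
Product: 3 3-formyl-4-(prop-2-yn-1-yloxy)benzonitrile
Conditions: K2CO3 (1.5 equiv), DMF, rt
Reagents that add atoms: none
Why: Williamson ether synthesis; the phenol is acidified by the ortho formyl and para cyano groups and its phenoxide is alkylated on oxygen by SN2.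

**Step 2**
Reactants: 3 3-formyl-4-(prop-2-yn-1-yloxy)benzonitrile
Product: 6 3-formyl-4-(propa-1,2-dien-1-yloxy)benzonitrile, via propargyl ether tert-butylimine 4 (not isolated), via allenyl ether tert-butylimine 5 (not isolated)
Conditions: tBuNH2 (2 equiv), 4 Å MS, THF, rt; KOtBu (0.3 equiv), 0 °C; aq. citric acid (pH 4), rt
Reagents that add atoms: water, O (the carbonyl oxygen of 6); tert-butylamine, CC(C)(C)N (its atoms stay in 4 and 5 only)
Why: One-pot sequence: the N-tert-butyl aldimine masks the aldehyde against Favorskii-type acetylide addition, catalytic tert-butoxide effects the propargyl-to-allenyl prototropic rearrangement, and mild aqueous acid cleaves the imine far faster than it hydrolyses an electron-poor aryl allenyl ether.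

**Step 3**
Reactants: 6 3-formyl-4-(propa-1,2-dien-1-yloxy)benzonitrile
Product: 8 (2S,3S)-3-hydroxy-2-(prop-1-en-2-yl)-2,3-dihydro-1-benzofuran-5-carbonitrile, via methylzinc alkoxide 7 (not isolated)
Conditions: Ni(cod)2 (10 mol %), L* (12 mol %; one antipode of the spirobiindane N,N-bis(1-phenylethyl)phosphoramidite SIPHOS-PE), Me2Zn (2.5 equiv), toluene, 0 °C, slow addition of 6; then H2O
Reagents that add atoms: dimethylzinc, C[Zn]C
Why: Proposed new method: an enantioselective, ligand-controlled version of the nickel/organozinc alkylative cyclization of allenyl aldehydes, here on an aryl allenyl ether; the closest known reaction types are the racemic, cis-selective Ni(cod)2/organozinc cyclization of carbon-tethered allenyl aldehydes and the nickel/chiral monophosphorus-ligand alkylative coupling of aldehydes with alkynes and Me2Zn. Zerovalent nickel bearing one L* binds the aldehyde and the internal C=C of the allenyl ether and undergoes oxidative cyclization, which forms the C2–C3 bond and an oxanickelacyclopentane whose nickel holds the C3 oxygen and the former central allene carbon as an alkenyl ligand. Me2Zn then takes the oxygen from nickel and hands over a methyl group, and C(sp2)–CH3 reductive elimination gives the isopropenyl group, alkoxide 7 and zerovalent nickel. Ring B closes in a 5-exo-trig mode at the carbonyl carbon; the three-atom tether (C3a, C7a, O1) lets only the oxygen-bearing allene carbon reach the aldehyde, whereas bonding at the terminal CH2 would need a seven-membered ring. C2 and C3 should come out cis because ring B and the nickelacycle share the C2–C3 bond and two fused five-membered rings can only be cis-fused, so the C3–O bond and the C2–alkenyl bond, both held by nickel, lie on one face. The absolute configuration is decided at C3 by the aldehyde face that L* exposes during oxidative cyclization, and C2 follows from the cis fusion. The step needs methyl transfer through ligated nickel to outrun direct addition of Me2Zn to the aldehyde and the ligand-free nickel pathway; the uncatalysed addition is slow in toluene at 0 °C, the nitrile is inert to Me2Zn, and a slight excess of L* over nickel with slow addition of 6 keeps unligated nickel low.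

**Step 4**
Reactants: 8 (2S,3S)-3-hydroxy-2-(prop-1-en-2-yl)-2,3-dihydro-1-benzofuran-5-carbonitrile
Product: 10 1-[(2S,3S)-3-hydroxy-2-(prop-1-en-2-yl)-2,3-dihydro-1-benzofuran-5-yl]ethan-1-one, via ketimine 9 (not isolated)
Conditions: MeMgBr (3.5 equiv), CuBr·SMe2 (5 mol %), THF, 0 → 50 °C; then 1 M aq. HCl, 0 °C
Reagents that add atoms: methylmagnesium bromide, C[Mg]Br; water, O
Why: Copper-assisted Grignard addition to the nitrile after deprotonation of C3–OH gives the N-magnesio ketimine, which cannot take a second methyl; brief cold acid hydrolyses 9 to the ketone, and the iminium or acyl group at C5 draws on the O1 lone pair so that ionisation at C3 is held back.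

**Step 5**
Reactants: 10 1-[(2S,3S)-3-hydroxy-2-(prop-1-en-2-yl)-2,3-dihydro-1-benzofuran-5-yl]ethan-1-one
Product: 11 (2S,3S)-5-acetyl-2-(prop-1-en-2-yl)-2,3-dihydro-1-benzofuran-3-yl acetate
Conditions: Ac2O (1.5 equiv), pyridine, DMAP (5 mol %), CH2Cl2, 0 °C → rt
Reagents that add atoms: acetic anhydride, CC(=O)OC(C)=O
Why: DMAP-catalysed acylation of the only free hydroxyl; the O–acyl bond is formed without touching the C3–O bond, so the configuration is retained.

**Step 6**
Reactants: 11 (2S,3S)-5-acetyl-2-(prop-1-en-2-yl)-2,3-dihydro-1-benzofuran-3-yl acetate
Product: 12 (2S,3S)-5-[(1R)-1-hydroxyethyl]-2-(prop-1-en-2-yl)-2,3-dihydro-1-benzofuran-3-yl acetate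
Conditions: RuCl[(R,R)-TsDPEN](p-cymene) (1 mol %), HCO2H/Et3N (5:2), EtOAc, 30 °C
Reagents that add atoms: none
Why: Noyori asymmetric transfer hydrogenation of an aryl methyl ketone; the R,R catalyst gives the R carbinol by the established sense for acetophenones, under pure catalyst control because ring B is remote, and the isolated alkene and the acetate are inert to the ruthenium hydride.

**Step 7**
Reactants: 12 (2S,3S)-5-[(1R)-1-hydroxyethyl]-2-(prop-1-en-2-yl)-2,3-dihydro-1-benzofuran-3-yl acetate; 13 (2E)-2-methylbut-2-enoyl chloride (tigloyl chloride)
Product: 14 (1R)-1-[(2S,3S)-3-acetoxy-2-(prop-1-en-2-yl)-2,3-dihydro-1-benzofuran-5-yl]ethyl (2E)-2-methylbut-2-enoate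
Conditions: pyridine (3 equiv), DMAP (10 mol %), CH2Cl2, 0 °C
Reagents that add atoms: none
Why: Acylation of the secondary benzylic alcohol under basic conditions with retention at C1' (no C–O cleavage, no acid that could ionise the para-alkoxybenzylic position); pyridine is too weak a base to deconjugate the acid chloride through a vinylketene.

**Step 8**
Reactants: 14 (1R)-1-[(2S,3S)-3-acetoxy-2-(prop-1-en-2-yl)-2,3-dihydro-1-benzofuran-5-yl]ethyl (2E)-2-methylbut-2-enoate
Product: 15 (1R)-1-[(2S,3S)-3-acetoxy-2-(3-hydroxyprop-1-en-2-yl)-2,3-dihydro-1-benzofuran-5-yl]ethyl (2E)-2-methylbut-2-enoate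
Conditions: SeO2 (0.5 equiv), tBuOOH (3 equiv, in decane), CH2Cl2, rt
Reagents that add atoms: tert-butyl hydroperoxide, CC(C)(C)OO (its oxygen is passed on through the SeO2 catalyst)
Why: Riley allylic oxidation (ene reaction, then [2,3]-sigmatropic shift, which returns the double bond to its place); the methyl C–H is preferred over the tertiary C2–H, the conjugated and electron-poor tiglate alkene should be inert to the electrophilic ene step, and any 16 formed by further oxidation is carried into step 9.

**Step 9**
Reactants: 15 (1R)-1-[(2S,3S)-3-acetoxy-2-(3-hydroxyprop-1-en-2-yl)-2,3-dihydro-1-benzofuran-5-yl]ethyl (2E)-2-methylbut-2-enoate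
Product: 16 (1R)-1-[(2S,3S)-3-acetoxy-2-(3-oxoprop-1-en-2-yl)-2,3-dihydro-1-benzofuran-5-yl]ethyl (2E)-2-methylbut-2-enoate
Conditions: MnO2 (activated, 15 equiv), CH2Cl2, rt
Reagents that add atoms: none
Why: Chemoselective oxidation of the primary allylic alcohol on the MnO2 surface under neutral, non-nucleophilic conditions, so the SN2'-labile enal, the C3 acetate and the C1' ester are not exposed to base, acid or amines.

## Compound list

1 | 3-formyl-4-hydroxybenzonitrile | N#Cc1ccc(O)c(C=O)c1 | starting material
2 | 3-bromoprop-1-yne (propargyl bromide) | C#CCBr | starting material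
3 | 3-formyl-4-(prop-2-yn-1-yloxy)benzonitrile | N#Cc1ccc(OCC#C)c(C=O)c1 | intermediate
4 | 3-[(E)-(tert-butylimino)methyl]-4-(prop-2-yn-1-yloxy)benzonitrile | N#Cc1ccc(OCC#C)c(/C=N/C(C)(C)C)c1 | intermediate (not isolated)
5 | 3-[(E)-(tert-butylimino)methyl]-4-(propa-1,2-dien-1-yloxy)benzonitrile | N#Cc1ccc(OC=C=C)c(/C=N/C(C)(C)C)c1 | intermediate (not isolated)
6 | 3-formyl-4-(propa-1,2-dien-1-yloxy)benzonitrile | N#Cc1ccc(OC=C=C)c(C=O)c1 | intermediate
7 | methylzinc (2S,3S)-5-cyano-2-(prop-1-en-2-yl)-2,3-dihydro-1-benzofuran-3-olate | C=C(C)[C@@H]1Oc2ccc(C#N)cc2[C@@H]1O[Zn]C | intermediate (not isolated)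
8 | (2S,3S)-3-hydroxy-2-(prop-1-en-2-yl)-2,3-dihydro-1-benzofuran-5-carbonitrile | C=C(C)[C@@H]1Oc2ccc(C#N)cc2[C@@H]1O | intermediate
9 | 1-[(2S,3S)-3-hydroxy-2-(prop-1-en-2-yl)-2,3-dihydro-1-benzofuran-5-yl]ethan-1-imine (formed as its magnesium salt) | C=C(C)[C@@H]1Oc2ccc(C(C)=N)cc2[C@@H]1O | intermediate (not isolated)
10 | 1-[(2S,3S)-3-hydroxy-2-(prop-1-en-2-yl)-2,3-dihydro-1-benzofuran-5-yl]ethan-1-one | C=C(C)[C@@H]1Oc2ccc(C(C)=O)cc2[C@@H]1O | intermediate
11 | (2S,3S)-5-acetyl-2-(prop-1-en-2-yl)-2,3-dihydro-1-benzofuran-3-yl acetate | C=C(C)[C@@H]1Oc2ccc(C(C)=O)cc2[C@@H]1OC(C)=O | intermediate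
12 | (2S,3S)-5-[(1R)-1-hydroxyethyl]-2-(prop-1-en-2-yl)-2,3-dihydro-1-benzofuran-3-yl acetate | C=C(C)[C@@H]1Oc2ccc([C@@H](C)O)cc2[C@@H]1OC(C)=O | intermediate
13 | (2E)-2-methylbut-2-enoyl chloride (tigloyl chloride) | C/C=C(\C)C(Cl)=O | starting material
14 | (1R)-1-[(2S,3S)-3-acetoxy-2-(prop-1-en-2-yl)-2,3-dihydro-1-benzofuran-5-yl]ethyl (2E)-2-methylbut-2-enoate | C=C(C)[C@@H]1Oc2ccc([C@@H](C)OC(=O)/C(C)=C/C)cc2[C@@H]1OC(C)=O | intermediate
15 | (1R)-1-[(2S,3S)-3-acetoxy-2-(3-hydroxyprop-1-en-2-yl)-2,3-dihydro-1-benzofuran-5-yl]ethyl (2E)-2-methylbut-2-enoate | C=C(CO)[C@@H]1Oc2ccc([C@@H](C)OC(=O)/C(C)=C/C)cc2[C@@H]1OC(C)=O | intermediate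
16 | (1R)-1-[(2S,3S)-3-acetoxy-2-(3-oxoprop-1-en-2-yl)-2,3-dihydro-1-benzofuran-5-yl]ethyl (2E)-2-methylbut-2-enoate | C=C(C=O)[C@@H]1Oc2ccc([C@@H](C)OC(=O)/C(C)=C/C)cc2[C@@H]1OC(C)=O | target

## Step count and risk

Total: 9 steps. Longest linear sequence: 9 steps, from 1 to 16.

**Step 3 (key step, proposed new method).** The most likely failure is insufficient enantiofacial discrimination. The ligand-free nickel pathway is itself productive, so any unligated nickel erodes the enantiomeric purity, and a bulky phosphoramidite may also slow the oxidative cyclization enough for direct methyl transfer to the aldehyde or allene oligomerisation to compete. The fallback uses known chemistry and sets out from 6. Cyclization under the known ligand-free conditions (Ni(cod)2, Me2Zn, THF, 0 °C) should give the racemic cis alcohol F1. Lipase-catalysed acetylation (immobilised Candida antarctica lipase B, vinyl acetate, MTBE) then resolves it; by the empirical size rule for secondary alcohols, with the aryl side as the large group, the 3S alcohol is expected to be acylated to give (2S,3S)-acetate F2. Methanolysis (K2CO3, MeOH, 0 °C) returns it to the route at 8. Should the enzyme prefer the antipode, the unreacted alcohol is 8 itself. The price is at most half of the material.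

**Step 8.** The risk is loss of site selectivity in the ene step (attack on the allylic methyl groups of the tiglate or abstraction of C2–H), over-oxidation, and acid-induced ionisation of the two benzylic esters by selenous acid. The fallback moves the allylic oxidation ahead of the tiglate and sets out from 11. SeO2/tBuOOH in CH2Cl2 gives allylic alcohol F3, which is silylated (TBSCl, imidazole, DMF) to silyl ether F4. Asymmetric transfer hydrogenation as in step 6 gives carbinol F5, and acylation with 13 as in step 7 gives tiglate F6. Desilylation with HF·pyridine buffered with pyridine in THF at 0 °C rejoins the route at 15.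

**Step 2.** The risk is incomplete masking of the aldehyde, so that base-mediated acetylide addition consumes material; a further prototropic shift to the 1-propynyl ether; and hydrolysis of the allenyl ether during imine cleavage. The fallback replaces in-situ protection by a redox detour and sets out from 3. NaBH4 in MeOH gives benzylic alcohol F7, KOtBu (1.5 equiv) in THF isomerises it to allenyl ether alcohol F8, and MnO2 in CH2Cl2 oxidises F8 to rejoin the route at 6.

**Step 4.** The risk is sluggish addition to the electron-rich nitrile, competing deprotonation at the allylic, α-oxygenated C2–H followed by Wittig-type rearrangement, and acid-promoted dehydration toward the aromatic benzofuran during imine hydrolysis. The fallback avoids a carbanionic methyl source and the ketone altogether and sets out from 8. DIBAL-H (2.5 equiv, CH2Cl2, −78 °C, then cold 1 M HCl) gives hydroxy aldehyde F9, and acetylation as in step 5 gives acetoxy aldehyde F10. Catalytic enantioselective methyl addition (Me2Zn, (2R)-(+)-3-exo-(dimethylamino)isoborneol, toluene, 0 °C), which is known to give R 1-arylethanols from aromatic aldehydes, rejoins the route directly at 12.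

## Further compounds

F1 | step 3 | racemic cis-3-hydroxy-2-(prop-1-en-2-yl)-2,3-dihydro-1-benzofuran-5-carbonitrile (both enantiomers written) | C=C(C)[C@@H]1Oc2ccc(C#N)cc2[C@@H]1O.C=C(C)[C@H]1Oc2ccc(C#N)cc2[C@H]1O
F2 | step 3 | (2S,3S)-5-cyano-2-(prop-1-en-2-yl)-2,3-dihydro-1-benzofuran-3-yl acetate | C=C(C)[C@@H]1Oc2ccc(C#N)cc2[C@@H]1OC(C)=O
F3 | step 8 | (2S,3S)-5-acetyl-2-(3-hydroxyprop-1-en-2-yl)-2,3-dihydro-1-benzofuran-3-yl acetate | C=C(CO)[C@@H]1Oc2ccc(C(C)=O)cc2[C@@H]1OC(C)=O
F4 | step 8 | (2S,3S)-5-acetyl-2-[3-(tert-butyldimethylsilyloxy)prop-1-en-2-yl]-2,3-dihydro-1-benzofuran-3-yl acetate | C=C(CO[Si](C)(C)C(C)(C)C)[C@@H]1Oc2ccc(C(C)=O)cc2[C@@H]1OC(C)=O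
F5 | step 8 | (2S,3S)-2-[3-(tert-butyldimethylsilyloxy)prop-1-en-2-yl]-5-[(1R)-1-hydroxyethyl]-2,3-dihydro-1-benzofuran-3-yl acetate | C=C(CO[Si](C)(C)C(C)(C)C)[C@@H]1Oc2ccc([C@@H](C)O)cc2[C@@H]1OC(C)=O
F6 | step 8 | (1R)-1-[(2S,3S)-3-acetoxy-2-[3-(tert-butyldimethylsilyloxy)prop-1-en-2-yl]-2,3-dihydro-1-benzofuran-5-yl]ethyl (2E)-2-methylbut-2-enoate | C=C(CO[Si](C)(C)C(C)(C)C)[C@@H]1Oc2ccc([C@@H](C)OC(=O)/C(C)=C/C)cc2[C@@H]1OC(C)=O
F7 | step 2 | 3-(hydroxymethyl)-4-(prop-2-yn-1-yloxy)benzonitrile | N#Cc1ccc(OCC#C)c(CO)c1
F8 | step 2 | 3-(hydroxymethyl)-4-(propa-1,2-dien-1-yloxy)benzonitrile | N#Cc1ccc(OC=C=C)c(CO)c1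
F9 | step 4 | (2S,3S)-3-hydroxy-2-(prop-1-en-2-yl)-2,3-dihydro-1-benzofuran-5-carbaldehyde | C=C(C)[C@@H]1Oc2ccc(C=O)cc2[C@@H]1O
F10 | step 4 | (2S,3S)-5-formyl-2-(prop-1-en-2-yl)-2,3-dihydro-1-benzofuran-3-yl acetate | C=C(C)[C@@H]1Oc2ccc(C=O)cc2[C@@H]1OC(C)=O
A1 | alternative 1 | 3-oxo-2-(prop-1-en-2-yl)-2,3-dihydro-1-benzofuran-5-carbonitrile (racemic, configurationally labile at C2) | C=C(C)C1Oc2ccc(C#N)cc2C1=O
A2 | alternative 2 | 4-hydroxy-3-[(2S,3S)-3-(prop-1-en-2-yl)oxiran-2-yl]benzonitrile (trans epoxide) | C=C(C)[C@@H]1O[C@H]1c1cc(C#N)ccc1O
A3 | alternative 3 | (2R)-2-(prop-1-en-2-yl)-2,3-dihydro-1-benzofuran-5-carbonitrile | C=C(C)[C@@H]1Oc2ccc(C#N)cc2C1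
A4 | alternative 3 | 4-hydroxy-3-(3-methylbut-2-en-1-yl)benzonitrile | CC(C)=CCc1cc(C#N)ccc1O
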